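The coupling partner is the reagent to follow in this flask, and the reckoning below counts what it spends on anything but substrate.

substrate 1.0 M; coupling partner 1.30 equiv (fed, over 5.0 h); protic impurity 1.00 M; time 25 h; the fed solution adds 0.25 times the starting volume

- why nothing more happens at 25 h, or that something still does (the coupling partner has run out first / all of the substrate has reacted / it is still moving)
- amount of target at 25 h, in percent of the substrate charged
- amount of side product at 25 h, in percent of the substrate charged

- a step written with two of one species runs at k times the square of its concentration and takes two of it each time
- amounts are per litre of the starting volume; all of the dose is in the solution fed
- the reaction counts as stopped when no species that holds the substrate changes by six tenths of a point or more over the second half of the time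
- run time (flask): 25 h

    substrate + coupling partner → target (k1 = 11 M⁻¹ h⁻¹)
    substrate + 2 coupling partner → side product (k2 = 6.7 M⁻² h⁻¹)
    coupling partner + protic impurity → quenched reagent (k3 = 0.25 M⁻¹ h⁻¹)
    coupling partner → decomposed reagent (k4 = 0.55 h⁻¹)

Fed coupling partner is either captured by substrate or lost, by decomposition or by quenching with the protic impurity. Capture to target and both losses are first order in [coupling partner], so that concentration cancels from their ratio and two times remain. With substrate at its charge in the final volume, the capture time is 6.82 min. The survival time against both losses, with the protic impurity diluted likewise, is 1.33 h. Their ratio is the loss ratio, ρ = 0.0852: equivalents lost per equivalent captured at full substrate.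

As substrate falls, capture slows in proportion, so the bill in equivalents for leaving a fraction n of substrate is the converted fraction plus ρ times the natural logarithm of the inverse of n. The 0.300 equiv beyond the first equivalent therefore pays for a logarithm of 3.52, leaving about 2.96% substrate. On this reckoning the coupling partner, though charged at 1.30 equiv, is the limiting reagent.

Early in the feed, with substrate near its charge, [coupling partner] is reckoned as feed rate times capture time, 0.0295 M, and that level held throughout gives about 1.80% side product and so about 95.2% target. The 15.0 survival times after the feed point to a stop for want of coupling partner.

The forecast also says the coupling partner has run out first, with target 91.5% (88% to 94%) and side product 2.5% (1.8% to 3.5%), on the ground that “decomposition and quenching waste enough of the 0.3 equiv excess to leave a few percent of substrate behind”. Its target is lower than this reckoning's, and its side product higher.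

In the simulation the coupling partner has run out first, with target 95.3% and side product 2.50%, so the forecast stands within tolerance.

At 25.0 h the flask holds 2.25% substrate and 0% coupling partner, and the bill for that substrate reading comes to 1.30 equiv against 1.30 equiv charged. The neighbour flask with 0.60 M substrate keeps the equivalents and the protic impurity, so its loss ratio is 0.142, larger than that of the first flask. Its reading of 6.96% substrate is billed at 1.31 equiv against the same charge, and that neighbour flask ends with 91.1% target.

The rate constants come from no measurement.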